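The spiro cyclopentanone (ring D: C9, C10H2, C11=O, C12H2, C13H–OH) is a mono-reduced cyclopentane-1,3-dione whose spiro atom C9 sits in cyclohexene ring A next to C1, the carbon bearing the side chain. C10–C13 are therefore taken from 3-ethoxycyclobut-2-enone and C9 is made the diazo carbon of a ring A 2-diazo ketone (C1=O). One operation inserts C9 into the C13–C10 bond: the four-membered ring grows into ring D, the quaternary centre forms, and a C1 ketone plus a vinylogous ester remain to carry the side chain and the C13 carbinol. The diazo ketone is a tricyclic lactone assembled by a Diels–Alder/aldol domino.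

Key step: step 7

Numbering used in all names: ring A = C1, C2, C3, C8, C7, C9 (C1=C2 in the target); ring B (cyclopentane) = C4, C5, C6, C7, C8; ring C (lactone) = C3, C14(=O), O, C4, C8; ring D = C9, C10, C11, C12, C13; C15 = side-chain methine on C1. "Lower face" of ring A is the face that carries C4 and C6; "upper face" carries H7, H8 and C14.

Remark: the absolute sense of the two catalyst-controlled steps (steps 2 and 10) is assigned by analogy with related substrates; the mirror-image catalyst or ligand would be used if the sense is the opposite.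

Step 1
Reactants: 1 (E)-hex-3-ene-2,5-dione
Product: 2 (E)-2,5-bis(triisopropylsilyloxy)hexa-1,3,5-triene
Conditions: i-Pr3SiOTf (2.2 equiv), Et3N, CH2Cl2, 0 °C
Reagents that add atoms: triisopropylsilyl trifluoromethanesulfonate, CC(C)[Si](OS(=O)(=O)C(F)(F)F)(C(C)C)C(C)C
Why: Soft enolization with a silyl triflate and an amine should convert both methyl ketones into silyl enol ethers at their only enolizable positions, leaving the E alkene untouched and setting no stereocentre.

Step 2
Reactants: 2 (E)-2,5-bis(triisopropylsilyloxy)hexa-1,3,5-triene; 3 ethyl (E)-4-oxobut-2-enoate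
Product: 6 enone ester (rings A and B cis-fused at C7–C8; C1–OSi(i-Pr)3 enol ether C1=C9; ethyl ester on C3 trans to C8–C4; ring B cyclopentenone with C6=O and C4=C5), via Diels–Alder aldehyde 4 (not isolated), via silyl aldol 5 (not isolated)
Conditions: (S)-1-(2-methylphenyl)-3,3-diphenyltetrahydro-1H,3H-pyrrolo[1,2-c][1,3,2]oxazaborole·HN(SO2CF3)2 (20 mol %), CH2Cl2, −78 °C; then Me3SiOTf (10 mol %), −78 to −40 °C; then DBU, 0 °C
Reagents that add atoms: none
Why: A catalytic asymmetric Diels–Alder reaction of the oxazaborolidinium-bound enal should join the nucleophilic CH2 terminus of the 2-silyloxydiene (C2) to C3 (β to the aldehyde) and place the endo aldehyde cis to the E side chain on C7, so that C3/C8 trans and C7/C8 cis follow from alkene geometry and the endo rule while the catalyst fixes the absolute sense; the remaining silyl enol ether then closes ring B by an intramolecular Mukaiyama aldol addition (five-membered ring) and DBU expels the silanolate (E1cB), leaving the cis ring fusion that is the stable one for the epimerizable C7.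

Step 3
Reactants: 6 enone ester
Product: 8 keto lactone (rings A, B and C; C6 ketone; lactone C14(=O)–O–C4; C1–OSi(i-Pr)3 enol ether), via enone acid 7 (not isolated)
Conditions: LiOH, THF–H2O, 0 °C; HCl (1 M) to pH 3; then PPTS (10 mol %), CH2Cl2, 25 °C
Reagents that add atoms: lithium hydroxide, [Li+].[OH-]
Why: Saponification frees the C3 carboxylic acid, which should add to C4 of the cyclopentenone in an acid-catalysed intramolecular oxa-Michael lactonization (5-exo-trig) that is possible only on the face of ring B carrying C3, so the C4–O bond is set cis to C8–C3 (H4 cis to H8).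

Step 4
Reactants: 8 keto lactone
Product: 9 tertiary alcohol (C6 bears CH3 and OH; OH cis to the C7–C9 bond; C1–OSi(i-Pr)3 enol ether retained)
Conditions: MeMgBr, anhydrous CeCl3, THF, −78 °C
Reagents that add atoms: methylmagnesium bromide, C[Mg]Br
Why: Organocerium 1,2-addition to the ring B ketone from the convex face (opposite rings A and C) should place the methyl group exo and the C6 hydroxyl endo, the weakly basic reagent avoiding β-elimination of the lactone oxygen and sparing the lactone and the silyl enol ether.

Step 5
Reactants: 9 tertiary alcohol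
Product: 11 hydroxymethylene ketone (C1 ketone; C9=CH–OH enol of the C9 formyl group), via keto acetal 10 (not isolated)
Conditions: HC(OMe)3, Me3SiOTf (10 mol %), CH2Cl2, −78 °C; then HCl (1 M), THF, 0 °C
Reagents that add atoms: trimethyl orthoformate, COC(OC)OC; water, O
Why: A Lewis-acid-catalysed Mukaiyama-type addition of the regiodefined C1 silyl enol ether (nucleophilic only at C9) to the dimethoxycarbenium ion, followed by acetal hydrolysis, should put the formyl group on C9 and nowhere else; C9 becomes trigonal again in the next step.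

Step 6
Reactants: 11 hydroxymethylene ketone
Product: 12 diazo ketone (C1=O; C9=N2; rings A, B and C; free C6–OH)
Conditions: 4-acetamidobenzenesulfonyl azide, Et3N, MeCN, 0 to 25 °C
Reagents that add atoms: 4-acetamidobenzenesulfonyl azide, CC(=O)Nc1ccc(cc1)S(=O)(=O)N=[N+]=[N-]
Why: Regitz deformylative diazo transfer: the enolate adds to the sulfonyl azide and the formyl group leaves as the N-formyl sulfonamide, which should place the diazo group regiospecifically on C9.

Step 7
Reactants: 12 diazo ketone; 13 3-ethoxycyclobut-2-en-1-one
Product: 15 spiro vinylogous ester (ring D: C9 spiro; C10H2 on the lower face; C11–OEt=C12H; C13=O on the upper face; C1 ketone retained), via aluminium alkoxide 14 (not isolated)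
Conditions: Me2AlCl (1.1 equiv), CH2Cl2, −78 °C; then 13 (1.5 equiv), −78 to −20 °C
Reagents that add atoms: none
Why: Proposed new method: Me2AlCl turns the C6 hydroxyl into an aluminium alkoxide that binds the carbonyl oxygen of 13, the nucleophilic diazo carbon C9 then adds to the activated carbonyl carbon C13, and a carbon of the four-membered ring (C10 or C12) migrates from C13 to C9 anti-periplanar to the departing N2, which inserts C9 into the ring; the closest known reaction type is the Lewis-acid-promoted (Me3Al, BF3 or Sc(OTf)3) Tiffeneau–Demjanov-type homologation of cyclobutanones by diazoalkanes and α-diazo esters, extended here to an α-diazo ketone and a cyclobutenone. No ring is closed by cyclization: ring D arises by the 1,2-shift that expands the four-membered ring by one atom and becomes spiro to ring A at C9. The one new stereocentre, C9, is controlled by the tether: the alkoxide on C6 (on C7, lower face of ring A) delivers the ketone to the lower face of C9, and because the migrating carbon enters anti to N2 it ends on that lower face (syn to C6, as C10) while C13 swings to the upper face. The step needs 1,2-addition instead of 1,4-addition to the vinylogous ester, which the seven-membered chelate (C9, C7, C6, O, Al, O, C13) should favour over attack at the more remote C11. Both possible migrations (C10 or C12) give the same conjugated vinylogous ester 15 after enol ether tautomerization, so migratory aptitude does not matter.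

Step 8
Reactants: 15 spiro vinylogous ester
Product: 16 enol triflate (C1–OTf; C1=C2)
Conditions: KN(SiMe3)2 (2.1 equiv), THF, −78 °C; then PhNTf2
Reagents that add atoms: N-phenylbis(trifluoromethanesulfonimide), O=S(=O)(N(c1ccccc1)S(=O)(=O)C(F)(F)F)C(F)(F)F
Why: With C9 quaternary the C1 ketone can enolize only towards C2, so kinetic deprotonation and O-triflation should give a single enol triflate, the ketone α-hydrogens being more acidic than the lactone α-hydrogen at C3 and the hindered C6 alkoxide staying untriflated at −78 °C.

Step 9
Reactants: 16 enol triflate; 17 methyl acrylate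
Product: 18 dienoate (methyl (E)-propenoate unit on C1; C1=C2 retained)
Conditions: Pd(OAc)2 (5 mol %), PPh3 (10 mol %), Et3N, DMF, 60 °C
Reagents that add atoms: none
Why: A Mizoroki–Heck reaction (oxidative addition of the alkenyl triflate to zerovalent palladium, syn insertion of the acrylate, syn β-hydride elimination) should give the E dienoate and bring in C15 and the ester carbons.

Step 10
Reactants: 18 dienoate; 19 isopropenylboronic acid pinacol ester
Product: 20 conjugate adduct (C15 bears isopropenyl, CH2CO2Me and C1; configuration as in the target)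
Conditions: [RhCl(C2H4)2]2 (3 mol %), (R)-BINAP (7 mol %), KOH (0.2 equiv), dioxane–H2O (10:1), 40 °C
Reagents that add atoms: none
Why: Rhodium-catalysed asymmetric 1,4-addition (Hayashi–Miyaura reaction) should deliver the isopropenyl group to the β-carbon C15, 1,6-addition being disfavoured because the δ-carbon C2 is a ring carbon of a trisubstituted alkene, and the chiral bisphosphine selects the face of C15.

Step 11
Reactants: 20 conjugate adduct
Product: 21 allylic alcohol (C13–OH on the side of ring D turned to C1; C11–OEt enol ether C11=C12)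
Conditions: NaBH4, CeCl3·7H2O, MeOH, −40 °C
Reagents that add atoms: none
Why: Luche 1,2-reduction of the vinylogous ester carbonyl: hydride should enter C13 from the ring D face turned to C7–H, away from the branched side chain on C1, which puts the hydroxyl on the C1 side as required and leaves esters, lactone and alkenes untouched.

Step 12
Reactants: 21 allylic alcohol
Product: 22 CNP0255095.1 (target)
Conditions: oxalic acid (0.1 M in H2O), THF, 0 °C
Reagents that add atoms: water, O
Why: Mild aqueous acid should protonate the enol ether at C12 and hydrolyse the resulting oxocarbenium ion to the C11 ketone (enol ether hydrolysis) at a temperature where the β-hydroxy ketone does not dehydrate.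

Compound list

1 | (E)-hex-3-ene-2,5-dione | CC(=O)/C=C/C(C)=O | starting material
2 | (E)-2,5-bis(triisopropylsilyloxy)hexa-1,3,5-triene | C=C(O[Si](C(C)C)(C(C)C)C(C)C)/C=C/C(=C)O[Si](C(C)C)(C(C)C)C(C)C | intermediate
3 | ethyl (E)-4-oxobut-2-enoate | CCOC(=O)/C=C/C=O | starting material
4 | Diels–Alder aldehyde: ethyl 6-formyl-3-(triisopropylsilyloxy)-5-[1-(triisopropylsilyloxy)ethenyl]cyclohex-3-ene-1-carboxylate (ester and formyl trans; formyl and silyloxyethenyl cis) | CC(C)[Si](C(C)C)(C(C)C)OC=1C[C@@H](C(=O)OCC)[C@H](C=O)[C@H](C(=C)O[Si](C(C)C)(C(C)C)C(C)C)C=1 | intermediate (not isolated)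
5 | silyl aldol: cis-fused rings A and B, C6 ketone, C4–OSi(i-Pr)3 (both C4 epimers), C3 ethyl ester, C1 silyl enol ether | CC(C)[Si](C(C)C)(C(C)C)OC=1C[C@@H](C(=O)OCC)[C@@H]2C(O[Si](C(C)C)(C(C)C)C(C)C)CC(=O)[C@@H]2C=1 | intermediate (not isolated)
6 | enone ester: cis-fused rings A and B, cyclopentenone (C6=O, C4=C5), C3 ethyl ester trans to C8–C4, C1 silyl enol ether | CC(C)[Si](C(C)C)(C(C)C)OC=1C[C@@H](C(=O)OCC)[C@@H]2C=CC(=O)[C@@H]2C=1 | intermediate
7 | enone acid: as 6 with a free C3 carboxylic acid | CC(C)[Si](C(C)C)(C(C)C)OC=1C[C@@H](C(=O)O)[C@@H]2C=CC(=O)[C@@H]2C=1 | intermediate (not isolated)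
8 | keto lactone: rings A, B, C; C6 ketone; lactone trans-fused to ring A and cis-fused to ring B; C1 silyl enol ether | CC(C)[Si](C(C)C)(C(C)C)OC=1C[C@H]2C(=O)O[C@@H]3CC(=O)[C@@H]([C@@H]32)C=1 | intermediate
9 | tertiary alcohol: as 8 with C6(CH3)(OH), OH cis to C7–C9 | CC(C)[Si](C(C)C)(C(C)C)OC=1C[C@H]2C(=O)O[C@@H]3C[C@](C)(O)[C@@H]([C@@H]32)C=1 | intermediate
10 | keto acetal: C1 ketone, C9–CH(OMe)2 (C9 configuration not assigned) | O=C1C[C@H]2C(=O)O[C@@H]3C[C@](C)(O)[C@@H]([C@@H]32)C1C(OC)OC | intermediate (not isolated)
11 | hydroxymethylene ketone: C1 ketone, C9=CH–OH (OH syn to C1=O) | O=C1C[C@H]2C(=O)O[C@@H]3C[C@](C)(O)[C@@H]([C@@H]32)/C1=C/O | intermediate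
12 | diazo ketone: C1 ketone, C9 diazo, rings A, B, C, free C6–OH | O=C1C[C@H]2C(=O)O[C@@H]3C[C@](C)(O)[C@@H]([C@@H]32)C1=[N+]=[N-] | intermediate
13 | 3-ethoxycyclobut-2-en-1-one | CCOC1=CC(=O)C1 | starting material
14 | aluminium alkoxide: C6–O–Al(CH3)Cl derivative of 12 | O=C1C[C@H]2C(=O)O[C@@H]3C[C@](C)(O[Al](C)Cl)[C@@H]([C@@H]32)C1=[N+]=[N-] | intermediate (not isolated)
15 | spiro vinylogous ester: ring D with C10H2 (lower face), C11(OEt)=C12H, C13=O (upper face); C1 ketone | O=C1C[C@H]2C(=O)O[C@@H]3C[C@](C)(O)[C@@H]([C@@H]32)[C@]12CC(OCC)=CC2=O | intermediate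
16 | enol triflate: C1–OSO2CF3, C1=C2 | O=S(=O)(OC1=C[C@H]2C(=O)O[C@@H]3C[C@](C)(O)[C@@H]([C@@H]32)[C@]12CC(OCC)=CC2=O)C(F)(F)F | intermediate
17 | methyl acrylate | C=CC(=O)OC | starting material
18 | dienoate: methyl (E)-3-(ring A C1-yl)propenoate, C1=C2 | COC(=O)/C=C/C1=C[C@H]2C(=O)O[C@@H]3C[C@](C)(O)[C@@H]([C@@H]32)[C@]12CC(OCC)=CC2=O | intermediate
19 | isopropenylboronic acid pinacol ester | CC(=C)B1OC(C)(C)C(C)(C)O1 | starting material
20 | conjugate adduct: complete side chain on C1; ring D still the ethyl vinylogous ester (C13=O) | C=C(C)[C@H](CC(=O)OC)C1=C[C@H]2C(=O)O[C@@H]3C[C@](C)(O)[C@@H]([C@@H]32)[C@]12CC(OCC)=CC2=O | intermediate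
21 | allylic alcohol: C13–OH, C11(OEt)=C12 enol ether | C=C(C)[C@H](CC(=O)OC)C1=C[C@H]2C(=O)O[C@@H]3C[C@](C)(O)[C@@H]([C@@H]32)[C@]12CC(OCC)=C[C@@H]2O | intermediate
22 | CNP0255095.1 | C=C(C)[C@H](CC(=O)OC)C1=C[C@H]2C(=O)O[C@@H]3C[C@](C)(O)[C@@H]([C@@H]32)[C@]12CC(=O)C[C@@H]2O | target

Total step count: 12. Longest linear sequence: 12 steps (from 1 to 22).

Steps most likely to fail

Step 7 (Proposed new method). What may go wrong: delivery of the cyclobutenone to the upper face of C9, conjugate (1,4-) attack on the vinylogous ester, or Lewis-acid-induced loss of N2 with a 1,2-hydride shift from C7. The fallback uses known chemistry, sets out from 12 and returns at 15. A Sc(OTf)3-catalysed homologation of the saturated, commercial 3-(benzyloxy)cyclobutan-1-one by 12, run with a chiral N,N′-dioxide ligand so that the reagent and not the substrate chooses the face of the diazo carbon, should give the benzyloxy spiro diketone F1. Hydrogenolysis (H2, Pd/C, EtOAc; no alkene is present at this stage) should give the hydroxy spiro diketone F2. Dess–Martin oxidation should give the spiro trione F3, whose 1,3-dione is converted by EtOH and TsOH (benzene, azeotropic removal of water) into the less hindered ethyl vinylogous ester, which is 15.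

Step 10. What may go wrong: slow insertion at the hindered β-carbon, competing 1,6-addition, poor facial selectivity at C15, or base-induced epimerization at C3 and migration of the C1=C2 alkene. The fallback sets out from 16 and returns at 20. Stille coupling of 16 with (E)-2-methyl-3-(tributylstannyl)prop-2-en-1-ol (Pd(PPh3)4, CuI, DMF, 25 °C) should give the dienyl alcohol F4. A Johnson–Claisen rearrangement (MeC(OMe)3, catalytic EtCO2H, toluene, 110 °C) then forms the C15–CH2CO2Me bond and the isopropenyl group in one [3,3] shift through a chair transition state on the dienol face turned away from ring D; the C15 epimers would be separated to give 20.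

Step 12. What may go wrong: acid-induced ionization of the allylic C13 hydroxyl, leading to the transposed cyclopentenone (Stork–Danheiser pathway) instead of the β-hydroxy ketone. The fallback sets out from 20 and returns at 22, and unmasks the ketone without acid at the carbinol stage. Hydrolysis of the vinylogous ester of 20 (HCl 1 M, THF, 25 °C) should give the spiro 1,3-dione F5. Silylation of its less hindered enol oxygen (t-BuMe2SiCl, imidazole, DMF) should give the silyl vinylogous ester F6. Luche reduction (NaBH4, CeCl3·7H2O, MeOH, −40 °C) should give the silyl enol ether carbinol F7, and buffered fluoride (Bu4NF, AcOH, THF, 0 °C) cleaves the silyl enol ether to the C11 ketone, giving 22.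

Further compounds

F1 | step 7 | benzyloxy spiro diketone (C11–OCH2Ph, either C11 epimer; C1 and C13 ketones) | O=C1C[C@H]2C(=O)O[C@@H]3C[C@](C)(O)[C@@H]([C@@H]32)[C@]12CC(OCc4ccccc4)CC2=O
F2 | step 7 | hydroxy spiro diketone (C11–OH) | O=C1C[C@H]2C(=O)O[C@@H]3C[C@](C)(O)[C@@H]([C@@H]32)[C@]12CC(O)CC2=O
F3 | step 7 | spiro trione (C1, C11 and C13 ketones; drawn in the keto form) | O=C1C[C@H]2C(=O)O[C@@H]3C[C@](C)(O)[C@@H]([C@@H]32)[C@]12CC(=O)CC2=O
F4 | step 10 | dienyl alcohol ((E)-3-hydroxy-2-methylprop-1-enyl group on C1) | OC/C(C)=C/C1=C[C@H]2C(=O)O[C@@H]3C[C@](C)(O)[C@@H]([C@@H]32)[C@]12CC(OCC)=CC2=O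
F5 | step 12 | spiro 1,3-dione with complete side chain (drawn in the keto form) | C=C(C)[C@H](CC(=O)OC)C1=C[C@H]2C(=O)O[C@@H]3C[C@](C)(O)[C@@H]([C@@H]32)[C@]12CC(=O)CC2=O
F6 | step 12 | silyl vinylogous ester (C11–OSiMe2t-Bu, C13=O) | C=C(C)[C@H](CC(=O)OC)C1=C[C@H]2C(=O)O[C@@H]3C[C@](C)(O)[C@@H]([C@@H]32)[C@]12CC(O[Si](C)(C)C(C)(C)C)=CC2=O
F7 | step 12 | silyl enol ether carbinol (C13–OH, C11–OSiMe2t-Bu) | C=C(C)[C@H](CC(=O)OC)C1=C[C@H]2C(=O)O[C@@H]3C[C@](C)(O)[C@@H]([C@@H]32)[C@]12CC(O[Si](C)(C)C(C)(C)C)=C[C@@H]2O
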